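**Retrosynthetic overview**
- Feature: in ring C, the carbonyl carbon C4 is bonded only to C4a of ring A and to C3. C3 is paired with C2, which bears ring B, and O1 sits on C8a next to C4a. C4 is therefore read as one molecule of CO, C3–C2 as a terminal arylacetylene, and C4a/C8a–O1 as an ortho-iodophenol.
- Last disconnection: the 5-OH (peri to C4=O) and the 3'-OH travel as a methyl ether and a benzyl ether. BCl3 frees both together from 3'-benzyloxy-4',5,6,7,8-pentamethoxyflavone.
- Ring A partner: 2-iodo-3,4,5,6-tetramethoxyphenol, made from 1,2,3,4-tetramethoxybenzene by formylation, peracid aryl migration and iodination of the only ring C–H left.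
- Ring B partner: 2-(benzyloxy)-4-ethynyl-1-methoxybenzene, made from isovanillin by benzylation and one-carbon homologation of the aldehyde.
- Ring order: rings A and B are bought as arenes. Ring C is the only ring built, in the three-component step.

Key step: step 6

Assumption: 1,2,3,4-tetramethoxybenzene is taken as a catalogue chemical, and because the target has no stereocentre no stereocontrol is planned.

**Step 1**
Reactants: 1 1,2,3,4-tetramethoxybenzene
Product: 3 2,3,4,5-tetramethoxybenzaldehyde, via aryl iminium salt 2 (not isolated)
Conditions: POCl3, DMF, 0 to 80 °C; then ice-water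
Reagents that add atoms: N,N-dimethylformamide, CN(C)C=O; water, O
Why: Vilsmeier–Haack formylation: the chloroiminium ion from DMF and POCl3 attacks one of the two symmetry-equivalent free positions of the electron-rich arene (ortho to one methoxy group, para to another), the iminium group of 2 blocks a second attack, and water hydrolyses 2 to the aldehyde.

**Step 2**
Reactants: 3 2,3,4,5-tetramethoxybenzaldehyde
Product: 5 2,3,4,5-tetramethoxyphenol, via aryl formate 4 (not isolated)
Conditions: mCPBA, CH2Cl2, 0 °C to rt; then Et3N, MeOH, rt, argon
Reagents that add atoms: meta-chloroperoxybenzoic acid, O=C(OO)c1cccc(Cl)c1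
Why: Baeyer–Villiger oxidation in its Dakin-type form: an aldehyde without a free ortho or para hydroxyl group responds poorly to alkaline H2O2, so a peracid is used, the aryl group with ortho and para methoxy donors migrates to oxygen in preference to hydride, and amine-catalysed methanolysis of formate 4 frees the air-sensitive phenol without strong base.

**Step 3**
Reactants: 5 2,3,4,5-tetramethoxyphenol
Product: 6 2-iodo-3,4,5,6-tetramethoxyphenol
Conditions: NIS (1.0 equiv), MeCN, −10 to 0 °C, dark
Reagents that add atoms: N-iodosuccinimide, O=C1CCC(=O)N1I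
Why: Electrophilic aromatic iodination: the only ring C–H of 5 lies ortho to the hydroxyl group, ortho to one methoxy group and para to another, so one equivalent of NIS at low temperature can give only this regioisomer.

**Step 4**
Reactants: 7 isovanillin (3-hydroxy-4-methoxybenzaldehyde)
Product: 8 3-benzyloxy-4-methoxybenzaldehyde
Conditions: BnBr, K2CO3, DMF, rt to 50 °C
Reagents that add atoms: benzyl bromide, BrCc1ccccc1
Why: Williamson ether synthesis: the phenoxide of isovanillin displaces bromide from benzyl bromide in an SN2 reaction, and the aldehyde and the methyl ether are inert to K2CO3.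

**Step 5**
Reactants: 8 3-benzyloxy-4-methoxybenzaldehyde
Product: 9 2-(benzyloxy)-4-ethynyl-1-methoxybenzene
Conditions: dimethyl (1-diazo-2-oxopropyl)phosphonate, K2CO3, MeOH, rt
Reagents that add atoms: dimethyl (1-diazo-2-oxopropyl)phosphonate, COP(=O)(OC)C(=[N+]=[N-])C(C)=O
Why: Ohira–Bestmann variant of the Seyferth–Gilbert homologation: methoxide deacetylates the reagent, the diazophosphonate anion olefinates the non-enolisable aldehyde, and loss of N2 with a 1,2-hydride shift gives the terminal alkyne under conditions that leave the benzyl ether alone.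

**Step 6**
Reactants: 6 2-iodo-3,4,5,6-tetramethoxyphenol; 9 2-(benzyloxy)-4-ethynyl-1-methoxybenzene (1.3 equiv)
Product: 12 3'-benzyloxy-4',5,6,7,8-pentamethoxyflavone, via ortho-hydroxyaryl ynone 10 (not isolated), via diethylamino enaminone 11 (not isolated)
Conditions: PdCl2(PPh3)2 (5 mol %), CO (20 bar), Et2NH, 120 °C, autoclave
Reagents that add atoms: carbon monoxide, [C-]#[O+]
Why: PdCl2(PPh3)2 is reduced in the amine to zerovalent palladium, which inserts into the C4a–I bond of 6; CO then inserts to give an aroyl complex of divalent palladium, the acetylide that diethylamine raises from 9 takes the place of iodide, and reductive elimination releases ynone 10 with C4a–C4 and C4–C3 in place. The closest known reaction type is the carbonylative Sonogashira annulation of ortho-iodophenols with terminal alkynes to chromones and flavones, run without CuI. Ring C closes in a 6-endo mode through O1–C2: diethylamine adds to C2 of 10 to give the push-pull enaminone 11, the C8a hydroxyl oxygen attacks the same carbon, and the amine leaves again. No stereocentre is formed. The step needs CO insertion to outrun direct alkynylation (the path to a benzofuran) and acetylide transfer to outrun amine capture of the aroyl complex, and CO pressure, the absence of copper, the fast migration of an electron-rich aryl group and the two ortho substituents, which screen the aroyl carbon from a branched amine more than from a rod-shaped acetylide, all push that way. It also needs 6-endo over 5-exo closure (the aurone path), which is secured because in 11 C3 is electron-rich and C2 is the only carbon left open to the oxygen nucleophile.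

**Step 7**
Reactants: 12 3'-benzyloxy-4',5,6,7,8-pentamethoxyflavone
Product: 14 Gardenin D (5,3'-dihydroxy-6,7,8,4'-tetramethoxyflavone), via bis(dichloroboryl) aryloxide 13 (not isolated)
Conditions: BCl3 (4 equiv), pentamethylbenzene (3 equiv), CH2Cl2, −78 to 0 °C; then 1 M aq. HCl, rt
Reagents that add atoms: none
Why: Lewis-acid ether cleavage with a cation scavenger: BCl3 ties the C4 carbonyl oxygen and the peri C5 methoxy oxygen into a six-membered chelate so that chloride removes only that methyl group, the benzyl ether leaves as a benzyl cation that pentamethylbenzene traps before it can alkylate rings A or B, and the four unchelated aryl methyl ethers should resist BCl3 at or below 0 °C.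

**Compound list**
1 | 1,2,3,4-tetramethoxybenzene | COc1ccc(OC)c(OC)c1OC | starting material
2 | N,N-dimethyl-(2,3,4,5-tetramethoxybenzylidene)iminium dichlorophosphate | C[N+](C)=Cc1cc(OC)c(OC)c(OC)c1OC.[O-]P(=O)(Cl)Cl | intermediate (not isolated)
3 | 2,3,4,5-tetramethoxybenzaldehyde | COc1cc(C=O)c(OC)c(OC)c1OC | intermediate
4 | 2,3,4,5-tetramethoxyphenyl formate | COc1cc(OC=O)c(OC)c(OC)c1OC | intermediate (not isolated)
5 | 2,3,4,5-tetramethoxyphenol | COc1cc(O)c(OC)c(OC)c1OC | intermediate
6 | 2-iodo-3,4,5,6-tetramethoxyphenol | Oc1c(I)c(OC)c(OC)c(OC)c1OC | intermediate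
7 | isovanillin | COc1ccc(C=O)cc1O | starting material
8 | 3-benzyloxy-4-methoxybenzaldehyde | COc1ccc(C=O)cc1OCc1ccccc1 | intermediate
9 | 2-(benzyloxy)-4-ethynyl-1-methoxybenzene | C#Cc1ccc(OC)c(OCc2ccccc2)c1 | intermediate
10 | 3-(3-benzyloxy-4-methoxyphenyl)-1-(2-hydroxy-3,4,5,6-tetramethoxyphenyl)prop-2-yn-1-one | COc1ccc(C#CC(=O)c2c(O)c(OC)c(OC)c(OC)c2OC)cc1OCc1ccccc1 | intermediate (not isolated)
11 | (E)-3-(3-benzyloxy-4-methoxyphenyl)-3-(diethylamino)-1-(2-hydroxy-3,4,5,6-tetramethoxyphenyl)prop-2-en-1-one | CCN(CC)/C(=C/C(=O)c1c(O)c(OC)c(OC)c(OC)c1OC)c1ccc(OC)c(OCc2ccccc2)c1 | intermediate (not isolated)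
12 | 3'-benzyloxy-4',5,6,7,8-pentamethoxyflavone | COc1ccc(-c2cc(=O)c3c(OC)c(OC)c(OC)c(OC)c3o2)cc1OCc1ccccc1 | intermediate
13 | 5-O,3'-O-bis(dichloroboryl) derivative of Gardenin D (5-O-boron chelated to the C4 carbonyl) | COc1ccc(-c2cc(=O)c3c(OB(Cl)Cl)c(OC)c(OC)c(OC)c3o2)cc1OB(Cl)Cl | intermediate (not isolated)
14 | Gardenin D, 5,3'-dihydroxy-6,7,8,4'-tetramethoxyflavone | COc1ccc(-c2cc(=O)c3c(O)c(OC)c(OC)c(OC)c3o2)cc1O | target

**Step count**
Total step count: 7.
Longest linear sequence: 5 steps (1 → 3 → 5 → 6 → 12 → 14). The ring B branch (7 → 8 → 9) joins at step 6.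

**Steps most likely to fail**

1. Step 6.
 - What may go wrong: oxidative addition and CO insertion may be slow at a C–I bond flanked by two oxygen substituents on a very electron-rich ring. Direct alkynylation, amine capture of the aroyl complex or hydrodeiodination could then take over.
 - Fallback: it sets out from phenol 5 and aldehyde 8 and comes back at 12, building ring C by condensation chemistry without palladium or CO. Phenol 5 would be C-acetylated at its one free ring position with Ac2O and BF3·OEt2 (O-acetylation and Fries shift, 80 °C) to 2'-hydroxy-3',4',5',6'-tetramethoxyacetophenone F1. Claisen–Schmidt condensation of this ketone with 8 (KOH, EtOH, rt) would give (E)-3-(3-benzyloxy-4-methoxyphenyl)-1-(2-hydroxy-3,4,5,6-tetramethoxyphenyl)prop-2-en-1-one F2. Oxidative cyclisation with catalytic I2 in DMSO at 130 °C would then form O1–C2, dehydrogenate C2–C3 and deliver 12.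

2. Step 7.
 - What may go wrong: once the first boron aryloxides are formed, neighbouring-group delivery of boron may carry the demethylation on to the C6 or C4' methoxy group. Alternatively, the two cleavages may not finish in the same temperature window.
 - Fallback: it sets out from 12 and comes back at 14, separating the two deprotections and using no Lewis acid. Hydrogenolysis (H2 1 atm, 10% Pd/C, EtOAc–MeOH, rt) would give 3'-hydroxy-4',5,6,7,8-pentamethoxyflavone F3. Brønsted-acid demethylation (conc. HCl, EtOH, reflux) would then give 14, because it acts only on the methoxy group that is activated by the protonated C4 carbonyl.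

3. Step 3.
 - What may go wrong: the electrophilic iodine source may oxidise the para-methoxyphenol by electron transfer and loss of methanol towards a quinone instead of substituting the ring.
 - Fallback: it sets out from 5 and comes back at 6, replacing electrophilic iodination by directed ortho-metalation. Phenol 5 would be protected with MeOCH2Cl and iPr2NEt in CH2Cl2 as 1,2,3,4-tetramethoxy-5-(methoxymethoxy)benzene F4. n-BuLi (THF, 0 °C) would remove the single ring proton, which lies between two coordinating oxygen substituents, to give 2,3,4,5-tetramethoxy-6-(methoxymethoxy)phenyllithium F5. I2 would convert it into 1-iodo-2,3,4,5-tetramethoxy-6-(methoxymethoxy)benzene F6, and HCl in MeOH at 40 °C would take off the acetal to return 6.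

**Further compounds**
F1 | step 6 | 2'-hydroxy-3',4',5',6'-tetramethoxyacetophenone | CC(=O)c1c(O)c(OC)c(OC)c(OC)c1OC
F2 | step 6 | (E)-3-(3-benzyloxy-4-methoxyphenyl)-1-(2-hydroxy-3,4,5,6-tetramethoxyphenyl)prop-2-en-1-one | COc1ccc(/C=C/C(=O)c2c(O)c(OC)c(OC)c(OC)c2OC)cc1OCc1ccccc1
F3 | step 7 | 3'-hydroxy-4',5,6,7,8-pentamethoxyflavone | COc1ccc(-c2cc(=O)c3c(OC)c(OC)c(OC)c(OC)c3o2)cc1O
F4 | step 3 | 1,2,3,4-tetramethoxy-5-(methoxymethoxy)benzene | COCOc1cc(OC)c(OC)c(OC)c1OC
F5 | step 3 | 2,3,4,5-tetramethoxy-6-(methoxymethoxy)phenyllithium | [Li]c1c(OCOC)c(OC)c(OC)c(OC)c1OC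
F6 | step 3 | 1-iodo-2,3,4,5-tetramethoxy-6-(methoxymethoxy)benzene | COCOc1c(I)c(OC)c(OC)c(OC)c1OC
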